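**Assumptions (one line):** The target is the 2,3-trans (2R,3R) 6-geranyl dihydroflavonol, as read from the SMILES. Compounds 1, 2, 4, 6, 9 and 12 are commercial (poly-L-leucine is bought or made from L-Leu NCA). Bases, catalysts, solvents, TBAF and ZnBr2 are given in the conditions and are not numbered.

## Retrosynthetic overview
1. Target (2R,3R)-dihydroflavonol ⇐ tri-MOM dihydroflavonol. The pyranone C-ring is closed last, by fluoride-triggered 6-exo-tet opening of a (2R,3S)-trans-α,β-epoxy ketone by the ortho phenoxide at the benzylic carbon (inversion). This sets C2, while C3 comes from the epoxide.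
2. Epoxy ketone ⇐ E-chalcone by nucleophilic asymmetric epoxidation (Juliá–Colonna). This is chemoselective and leaves the geranyl alkenes intact, whereas OsO4 or peracids would attack them.
3. Chalcone ⇐ Claisen–Schmidt of a regio-differentiated acetophenone (2',4'-di-OMOM, 6'-OTIPS, 3'-geranyl) with MOM-isovanillin.
4. The ring-closing oxygen is the 6'-O, remote from the geranyl group, which guarantees 6- rather than 8-geranyl. The acetophenone comes from phloroacetophenone by 4'-MOM protection, C-geranylation, sterically selective 6'-silylation and 2'-MOM protection.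

## Route

**Step 1**
Reactants: 1 (phloroacetophenone), 2 (MOMCl)
Product: 3 (2',6'-dihydroxy-4'-MOM-oxyacetophenone)
Conditions: MOMCl (1.0 equiv), K2CO3, acetone, 0 °C → rt
Reagents that add atoms: MOMCl, COCCl
Why: The 4'-OH is the most acidic and is not H-bond chelated to the C=O, so it alkylates first (Williamson-type O-alkylation). Over-alkylated material is removed chromatographically.

**Step 2**
Reactants: 3, 4 (geranyl bromide)
Product: 5 (3'-geranyl-2',6'-dihydroxy-4'-MOM-oxyacetophenone)
Conditions: geranyl bromide (1.1 equiv), KOH, MeOH/H2O, 0 °C → rt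
Reagents that add atoms: geranyl bromide, CC(C)=CCC/C(C)=C/CBr (E)
Why: In protic aqueous base the phenoxide O is H-bonded and C-alkylates ortho (Friedel–Crafts-type C-allylation of a phloroglucinol). Positions 3' and 5' of 3 are equivalent, so there is no regiochemical ambiguity, and the E-geranyl geometry is retained.

**Step 3**
Reactants: 5, 6 (TIPSCl)
Product: 7 (6'-OTIPS-2'-hydroxy-3'-geranyl-4'-MOM-oxyacetophenone)
Conditions: TIPSCl (1.1 equiv), imidazole, DMF, 40 °C
Reagents that add atoms: TIPSCl, CC(C)[Si](Cl)(C(C)C)C(C)C
Why: The bulky silyl chloride reacts at the unhindered 6'-OH rather than the 2'-OH, which is flanked by the acetyl and geranyl groups. This makes the future ring oxygen the one remote from geranyl (silylation of an alcohol).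

**Step 4**
Reactants: 7, 2 (MOMCl)
Product: 8 (2',4'-bis-MOM-6'-OTIPS-3'-geranylacetophenone)
Conditions: NaH, then MOMCl, THF/DMF, 0 °C → rt
Reagents that add atoms: MOMCl, COCCl
Why: The small MOM electrophile alkylates the hindered chelated phenoxide, and TIPS survives NaH (Williamson-type MOM protection).

**Step 5**
Reactants: 9 (isovanillin), 2 (MOMCl)
Product: 10 (4-methoxy-3-(methoxymethoxy)benzaldehyde)
Conditions: MOMCl, i-Pr2NEt, CH2Cl2, 0 °C → rt
Reagents that add atoms: MOMCl, COCCl
Why: Simple MOM protection of the 3-phenol. MOM is base-stable for the aldol and epoxidation steps and is removed at the end with the A-ring MOMs.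

**Step 6**
Reactants: 8, 10
Product: 11 ((E)-chalcone)
Conditions: KOH, EtOH/H2O, rt, 48 h
Reagents that add atoms: none (H2O is lost)
Why: Claisen–Schmidt aldol condensation. The ortho-dioxygenated ketone enolizes under strong base, the aryl TIPS ether is robust to hydroxide at rt, and E-selectivity is thermodynamic.

**Step 7**
Reactants: 11, 12 (hydrogen peroxide as urea·H2O2)
Product: 13 ((2R,3S)-trans-epoxy ketone)
Conditions: poly-L-leucine, urea·H2O2, DBU, THF, rt
Reagents that add atoms: hydrogen peroxide (urea adduct), OO (adds one O)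
Why: Juliá–Colonna (Weitz–Scheffer-type) nucleophilic epoxidation. The helical poly-L-Leu delivers HOO⁻ to one enone face and sets both epoxide carbons (2R,3S) in a trans epoxide. It is the antipode of the poly-D-Leu series that gives (2S,3R). The geranyl alkenes are not electrophilic-oxidation targets under these conditions.

**Step 8**
Reactants: 13
Product: 14 ((2R,3R)-3-hydroxy-5,7,3'-tri-MOM-6-geranyl-4'-methoxyflavanone)
Conditions: TBAF (1.2 equiv), THF, –20 → 0 °C, 30 min; quench with sat. NH4Cl
Reagents that add atoms: none
Why: Proposed new method: F⁻ removes the 6'-OTIPS group to give the phenoxide, which opens the epoxide at the benzylic carbon (6-exo-tet, SN2 with inversion) to give C2 = R. The epoxide oxygen stays on Cα as the 3-OH (C3 = R), and trans epoxide gives the 2,3-trans product. The closest known reaction types are the AFO-type cyclization of 2'-hydroxychalcone epoxides to trans-dihydroflavonols and fluoride-triggered intramolecular SN2. The ring closes through the 6'-O because the 2'-O is MOM-capped.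

**Step 9**
Reactants: 14
Product: 15 (target, 4'-O-methyldiplacol)
Conditions: ZnBr2, n-PrSH, CH2Cl2, 0 °C → rt, 30 min
Reagents that add atoms: none
Why: Lewis-acid/thiol cleavage of aryl MOM acetals. The thiol traps the oxocarbenium, minimizing acid-induced geranyl cyclization. The 2,3-trans centers do not epimerize under these acidic, non-enolizing conditions.

## Compound list
1 | 2',4',6'-trihydroxyacetophenone | CC(=O)c1c(O)cc(O)cc1O | starting material
2 | chloromethyl methyl ether (MOMCl) | COCCl | starting material (reagent)
3 | 1-[2,6-dihydroxy-4-(methoxymethoxy)phenyl]ethanone | CC(=O)c1c(O)cc(OCOC)cc1O | intermediate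
4 | geranyl bromide | BrC/C=C(\C)CCC=C(C)C | starting material (reagent)
5 | 1-[3-geranyl-2,6-dihydroxy-4-(methoxymethoxy)phenyl]ethanone | CC(=O)c1c(O)c(C/C=C(\C)CCC=C(C)C)c(OCOC)cc1O | intermediate
6 | triisopropylsilyl chloride | CC(C)[Si](Cl)(C(C)C)C(C)C | starting material (reagent)
7 | 1-[3-geranyl-2-hydroxy-4-(methoxymethoxy)-6-(triisopropylsilyloxy)phenyl]ethanone | CC(=O)c1c(O)c(C/C=C(\C)CCC=C(C)C)c(OCOC)cc1O[Si](C(C)C)(C(C)C)C(C)C | intermediate
8 | 1-[3-geranyl-2,4-bis(methoxymethoxy)-6-(triisopropylsilyloxy)phenyl]ethanone | CC(=O)c1c(OCOC)c(C/C=C(\C)CCC=C(C)C)c(OCOC)cc1O[Si](C(C)C)(C(C)C)C(C)C | intermediate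
9 | isovanillin (3-hydroxy-4-methoxybenzaldehyde) | COc1ccc(C=O)cc1O | starting material
10 | 4-methoxy-3-(methoxymethoxy)benzaldehyde | COc1ccc(C=O)cc1OCOC | intermediate
11 | (E)-chalcone: 1-[A-ring of 8]-3-[4-methoxy-3-(methoxymethoxy)phenyl]prop-2-en-1-one | COc1ccc(/C=C/C(=O)c2c(OCOC)c(C/C=C(\C)CCC=C(C)C)c(OCOC)cc2O[Si](C(C)C)(C(C)C)C(C)C)cc1OCOC | intermediate
12 | hydrogen peroxide (as urea·H2O2) | OO | starting material (reagent)
13 | (2R,3S)-trans-2,3-epoxy-1,3-diaryl-propan-1-one (epoxide of 11) | COc1ccc([C@@H]2O[C@H]2C(=O)c2c(OCOC)c(C/C=C(\C)CCC=C(C)C)c(OCOC)cc2O[Si](C(C)C)(C(C)C)C(C)C)cc1OCOC | intermediate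
14 | (2R,3R)-3-hydroxy-5,7,3'-tri-MOM-6-geranyl-4'-methoxyflavanone | COc1ccc([C@H]2Oc3cc(OCOC)c(C/C=C(\C)CCC=C(C)C)c(OCOC)c3C(=O)[C@@H]2O)cc1OCOC | intermediate
15 | 4'-O-methyldiplacol | COc1ccc([C@H]2Oc3cc(O)c(C/C=C(\C)CCC=C(C)C)c(O)c3C(=O)[C@@H]2O)cc1O | target

**Total steps:** 9 (step 5 is a parallel branch). **Longest linear sequence:** 8 steps (1 → 2 → 3 → 4 → 6 → 7 → 8 → 9).

## Three steps most likely to fail
1. **Step 7 (asymmetric epoxidation of the hindered, electron-rich chalcone):** conversion and ee may be low.
   Fallback: change the approach to Sharpless asymmetric epoxidation of (E)-3-[4-methoxy-3-(MOM-oxy)phenyl]allyl alcohol. Oxidize the epoxy alcohol to the epoxy Weinreb amide, then add the aryllithium from the bromide of the 2,4-bis-MOM-6-OTIPS-3-geranyl-arene to give epoxy ketone 13.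
2. **Step 8 (desilylative 6-exo cyclization):** competing 5-exo attack at Cα (aurone-type product), and C3 epimerization or ring-opening under basic TBAF.
   Fallback: desilylate with HF·pyridine to the neutral phenol epoxide, then cyclize by Lewis-acid catalysis (Sc(OTf)3, CH2Cl2, –20 °C). This swaps a base-triggered phenoxide SN2 for acid-activated benzylic opening.
3. **Step 2 (C-geranylation):** low yield from O- versus C-alkylation, dialkylation and SN2' (branched) geranyl.
   Fallback: iodinate 3 ortho to the free OH (NIS), then Pd-catalyzed Negishi coupling with geranylzinc bromide. This retains the E geometry and avoids the direct alkylation.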